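**Retrosynthetic overview**
- The target comes from regioselective saponification of a 2,5-dimethoxyquinone, itself made by oxidative demethylation of a 2,3,5,6-tetramethoxyaryl unit; the quinone ring is bought as an arene, not built.
- The ArCH2–C(sp2) bond and the (E)-trisubstituted olefin come from Zr-catalysed methylalumination of a terminal alkyne and Pd-catalysed coupling with a benzylic chloride.
- The (S)-α-cyclogeranyl alkyne (the only stereocentre, the ring–chain bond and the position of the ring olefin) comes from a proposed Cu-catalysed enantioselective conjugate addition to 2,4,4-trimethylcyclohexenone, enolate triflation and triflate reduction.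
- Ring order: the carbocycle is the only ring constructed (first step, acid-catalysed Robinson annulation of isobutyraldehyde and ethyl vinyl ketone); the quinone ring is unveiled last.

Assumption: the sense of induction of the catalyst in step 3 cannot be predicted with certainty, so the ligand antipode is fixed after one scouting run (both antipodes come from commercial leucinol).

**Route**

Step 1
Reactants: 1 2-methylpropanal (isobutyraldehyde); 2 pent-1-en-3-one (ethyl vinyl ketone)
Product: 5 2,4,4-trimethylcyclohex-2-en-1-one, via keto-aldehyde 3 (not isolated), via ketol 4 (not isolated)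
Conditions: H2SO4 (cat.), toluene, reflux, Dean–Stark
Reagents that add atoms: none
Why: Acid-catalysed Michael addition of the aldehyde enol to the enone followed by intramolecular aldol condensation (Robinson annulation); after the Michael step the aldehyde has no α-hydrogen, so only the ethyl-ketone CH2 can close onto it and a single six-membered enone results, with no stereocentre formed.

Step 2
Reactants: 6 (4-bromobut-1-yn-1-yl)trimethylsilane
Product: 7 [4-(trimethylsilyl)but-3-yn-1-yl]magnesium bromide (titrated Et2O solution)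
Conditions: Mg turnings, I2 (cat.), Et2O, reflux
Reagents that add atoms: magnesium, [Mg]
Why: Magnesium insertion into the primary C–Br bond (Grignard formation); the silyl cap removes the acidic alkyne proton.

Step 3
Reactants: 5 2,4,4-trimethylcyclohex-2-en-1-one; 7 [4-(trimethylsilyl)but-3-yn-1-yl]magnesium bromide
Product: 9 (3S)-2,4,4-trimethyl-3-[4-(trimethylsilyl)but-3-yn-1-yl]cyclohex-1-en-1-yl trifluoromethanesulfonate, via magnesium enolate 8 (not isolated)
Conditions: Cu(OTf)2 (5 mol %), chiral leucinol-derived N-mesityl hydroxyalkyl imidazolinium PF6 salt (7 mol %) of the sense that gives the (3S) product, Et2O, −30 °C, slow addition of 7 (1.4 equiv); then Comins' reagent (1.6 equiv), THF/DMPU, −30 °C → rt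
Reagents that add atoms: Comins' reagent, N-(5-chloropyridin-2-yl)-1,1,1-trifluoro-N-[(trifluoromethyl)sulfonyl]methanesulfonamide, O=S(=O)(N(c1ccc(Cl)cn1)S(=O)(=O)C(F)(F)F)C(F)(F)F
Why: Proposed new method: copper-catalysed enantioselective conjugate addition of a functionalised primary alkyl Grignard reagent to an α-methyl-γ,γ-dimethyl cyclohexenone, whose β-CH is flanked by two fully substituted carbons, with in-flask O-triflation of the tetrasubstituted magnesium enolate; the Grignard reagent deprotonates the imidazolinium salt to an alkoxide-tethered NHC–copper species, the magnesium alkoxide arm binds the enone carbonyl while the monovalent copper alkyl π-complexes C2=C3, oxidative addition gives a trivalent copper β-alkyl enolate and reductive elimination forms the C3–C bond on the Si face of C3 selected by the chiral chelate, which sets the (S) centre; the regiodefined enolate is then sulfonylated on oxygen so that the later ring olefin is fixed at C1=C2; the γ-gem-dimethyl group is tolerated in copper-catalysed dialkylzinc additions to 4,4-dimethylcyclohexenone, the α-methyl group in Grignard additions to 2-methylcyclohexenone, and the same NHC–copper catalysts even add to β,β-disubstituted enones, so the combination is reasonable; closest known reaction type: copper/NHC-catalysed asymmetric conjugate addition of Grignard reagents to 2- or 3-substituted cyclohexenones with trapping of the magnesium enolate.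

Step 4
Reactants: 9 (3S)-2,4,4-trimethyl-3-[4-(trimethylsilyl)but-3-yn-1-yl]cyclohex-1-en-1-yl trifluoromethanesulfonate
Product: 10 trimethyl{4-[(1S)-2,6,6-trimethylcyclohex-2-en-1-yl]but-1-yn-1-yl}silane
Conditions: Pd(OAc)2 (5 mol %), PPh3 (10 mol %), HCO2H, n-Bu3N, DMF, 60 °C
Reagents that add atoms: none
Why: Palladium-catalysed formate reduction of an enol triflate (oxidative addition to zerovalent palladium, formate exchange, decarboxylation to a palladium hydride, reductive elimination) swaps OTf for H at the vinylic carbon, so the olefin stays at the α-cyclogeranyl position and the allylic (S) centre is untouched.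

Step 5
Reactants: 10 trimethyl{4-[(1S)-2,6,6-trimethylcyclohex-2-en-1-yl]but-1-yn-1-yl}silane
Product: 11 (6S)-6-(but-3-yn-1-yl)-1,5,5-trimethylcyclohex-1-ene
Conditions: K2CO3, MeOH, rt
Reagents that add atoms: none
Why: Methoxide-catalysed protodesilylation of the alkynylsilane leaves olefin and stereocentre untouched.

Step 6
Reactants: 12 1,2,4,5-tetramethoxybenzene
Product: 15 2,3,5,6-tetramethoxybenzaldehyde, via aryllithium 13 (not isolated), via lithium hemiaminolate 14 (not isolated)
Conditions: n-BuLi, TMEDA, THF, 0 °C; DMF, −78 °C → rt; H2O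
Reagents that add atoms: N,N-dimethylformamide, CN(C)C=O
Why: Directed ortho-lithiation at a C–H flanked by two methoxy groups (both ring C–H are equivalent) and formylation of the aryllithium with DMF, the tetrahedral adduct collapsing on aqueous work-up.

Step 7
Reactants: 15 2,3,5,6-tetramethoxybenzaldehyde
Product: 16 (2,3,5,6-tetramethoxyphenyl)methanol
Conditions: NaBH4, MeOH, 0 °C
Reagents that add atoms: none
Why: Borohydride reduction of the aryl aldehyde to the benzylic alcohol.

Step 8
Reactants: 16 (2,3,5,6-tetramethoxyphenyl)methanol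
Product: 17 3-(chloromethyl)-1,2,4,5-tetramethoxybenzene
Conditions: SOCl2, pyridine, CH2Cl2, 0 °C
Reagents that add atoms: thionyl chloride, O=S(Cl)Cl
Why: Deoxychlorination through the chlorosulfite with displacement by chloride; pyridine takes up the acid so the electron-rich benzylic chloride does not self-alkylate.

Step 9
Reactants: 11 (6S)-6-(but-3-yn-1-yl)-1,5,5-trimethylcyclohex-1-ene; 17 3-(chloromethyl)-1,2,4,5-tetramethoxybenzene
Product: 19 1,2,4,5-tetramethoxy-3-{(2E)-3-methyl-5-[(1S)-2,6,6-trimethylcyclohex-2-en-1-yl]pent-2-en-1-yl}benzene, via alkenylalane 18 (not isolated)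
Conditions: AlMe3 (2 equiv), Cp2ZrCl2 (0.25 equiv), CH2Cl2, 0 °C → rt; evaporate; then 17, Pd(PPh3)4 (5 mol %), THF, rt
Reagents that add atoms: trimethylaluminium, C[Al](C)C
Why: Negishi zirconium-catalysed methylalumination adds Me and Al syn across the terminal alkyne with Me on the internal carbon, and the palladium-catalysed alkenylalane–benzylic chloride cross-coupling proceeds with retention, which fixes the (E) geometry; the ring olefin and the remote stereocentre are spectators.

Step 10
Reactants: 19 1,2,4,5-tetramethoxy-3-{(2E)-3-methyl-5-[(1S)-2,6,6-trimethylcyclohex-2-en-1-yl]pent-2-en-1-yl}benzene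
Product: 20 2,5-dimethoxy-3-{(2E)-3-methyl-5-[(1S)-2,6,6-trimethylcyclohex-2-en-1-yl]pent-2-en-1-yl}cyclohexa-2,5-diene-1,4-dione
Conditions: (NH4)2Ce(NO3)6 (2.5 equiv), MeCN/H2O, 0 °C, 20 min
Reagents that add atoms: water, O
Why: Oxidative demethylation by tetravalent cerium: the arene radical cation is attacked by water at two para methoxy-bearing carbons and loses two methanol to give the para-quinone (either para pair gives the same quinone), and trisubstituted olefins survive short exposure at 0 °C.

Step 11
Reactants: 20 2,5-dimethoxy-3-{(2E)-3-methyl-5-[(1S)-2,6,6-trimethylcyclohex-2-en-1-yl]pent-2-en-1-yl}cyclohexa-2,5-diene-1,4-dione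
Product: 22 2-hydroxy-5-methoxy-3-{(2E)-3-methyl-5-[(1S)-2,6,6-trimethylcyclohex-2-en-1-yl]pent-2-en-1-yl}cyclohexa-2,5-diene-1,4-dione (CNP0018448.1), via potassium salt 21 (not isolated)
Conditions: KOH (2 equiv), MeOH/H2O, 0 °C → rt; then 1 M HCl, 0 °C, to pH 3
Reagents that add atoms: potassium hydroxide, [K+].[OH-]
Why: Saponification of a vinylogous ester by addition–elimination is selective for the methoxy group squeezed between the side chain and a carbonyl (twisted out of conjugation, hence the more electrophilic carbon) and stops after one hydrolysis because the hydroxyquinone anion is deactivated; cold dilute acid then frees the target without touching the olefins.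

**Compound list**

1 | 2-methylpropanal (isobutyraldehyde) | CC(C)C=O | starting material
2 | pent-1-en-3-one (ethyl vinyl ketone) | CCC(=O)C=C | starting material
3 | 2,2-dimethyl-5-oxoheptanal | CCC(=O)CCC(C)(C)C=O | intermediate
4 | 3-hydroxy-2,4,4-trimethylcyclohexan-1-one (stereoisomer mixture) | CC1C(O)C(C)(C)CCC1=O | intermediate
5 | 2,4,4-trimethylcyclohex-2-en-1-one | CC1=CC(C)(C)CCC1=O | intermediate
6 | (4-bromobut-1-yn-1-yl)trimethylsilane | C[Si](C)(C)C#CCCBr | starting material
7 | [4-(trimethylsilyl)but-3-yn-1-yl]magnesium bromide | C[Si](C)(C)C#CCC[Mg]Br | intermediate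
8 | bromomagnesium (3S)-2,4,4-trimethyl-3-[4-(trimethylsilyl)but-3-yn-1-yl]cyclohex-1-en-1-olate | C[Si](C)(C)C#CCC[C@@H]1C(C)=C(O[Mg]Br)CCC1(C)C | intermediate
9 | (3S)-2,4,4-trimethyl-3-[4-(trimethylsilyl)but-3-yn-1-yl]cyclohex-1-en-1-yl trifluoromethanesulfonate | C[Si](C)(C)C#CCC[C@@H]1C(C)=C(OS(=O)(=O)C(F)(F)F)CCC1(C)C | intermediate
10 | trimethyl{4-[(1S)-2,6,6-trimethylcyclohex-2-en-1-yl]but-1-yn-1-yl}silane | C[Si](C)(C)C#CCC[C@@H]1C(C)=CCCC1(C)C | intermediate
11 | (6S)-6-(but-3-yn-1-yl)-1,5,5-trimethylcyclohex-1-ene | C#CCC[C@@H]1C(C)=CCCC1(C)C | intermediate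
12 | 1,2,4,5-tetramethoxybenzene | COc1cc(OC)c(OC)cc1OC | starting material
13 | (2,3,5,6-tetramethoxyphenyl)lithium | COc1cc(OC)c(OC)c([Li])c1OC | intermediate
14 | lithium (dimethylamino)(2,3,5,6-tetramethoxyphenyl)methanolate | COc1cc(OC)c(OC)c(C(O[Li])N(C)C)c1OC | intermediate
15 | 2,3,5,6-tetramethoxybenzaldehyde | COc1cc(OC)c(OC)c(C=O)c1OC | intermediate
16 | (2,3,5,6-tetramethoxyphenyl)methanol | COc1cc(OC)c(OC)c(CO)c1OC | intermediate
17 | 3-(chloromethyl)-1,2,4,5-tetramethoxybenzene | COc1cc(OC)c(OC)c(CCl)c1OC | intermediate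
18 | dimethyl{(1E)-2-methyl-4-[(1S)-2,6,6-trimethylcyclohex-2-en-1-yl]but-1-en-1-yl}alumane | C[Al](C)/C=C(\C)CC[C@@H]1C(C)=CCCC1(C)C | intermediate
19 | 1,2,4,5-tetramethoxy-3-{(2E)-3-methyl-5-[(1S)-2,6,6-trimethylcyclohex-2-en-1-yl]pent-2-en-1-yl}benzene | COc1cc(OC)c(OC)c(C/C=C(\C)CC[C@@H]2C(C)=CCCC2(C)C)c1OC | intermediate
20 | 2,5-dimethoxy-3-{(2E)-3-methyl-5-[(1S)-2,6,6-trimethylcyclohex-2-en-1-yl]pent-2-en-1-yl}cyclohexa-2,5-diene-1,4-dione | COC1=CC(=O)C(OC)=C(C/C=C(\C)CC[C@@H]2C(C)=CCCC2(C)C)C1=O | intermediate
21 | potassium 4-methoxy-3,6-dioxo-2-{(2E)-3-methyl-5-[(1S)-2,6,6-trimethylcyclohex-2-en-1-yl]pent-2-en-1-yl}cyclohexa-1,4-dien-1-olate | COC1=CC(=O)C([O-])=C(C/C=C(\C)CC[C@@H]2C(C)=CCCC2(C)C)C1=O.[K+] | intermediate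
22 | 2-hydroxy-5-methoxy-3-{(2E)-3-methyl-5-[(1S)-2,6,6-trimethylcyclohex-2-en-1-yl]pent-2-en-1-yl}cyclohexa-2,5-diene-1,4-dione (CNP0018448.1) | COC1=CC(=O)C(O)=C(C/C=C(\C)CC[C@@H]2C(C)=CCCC2(C)C)C1=O | target

**Summary**

Total step count: 11. Longest linear sequence: 7 steps (steps 1, 3, 4, 5, 9, 10, 11).

**Three steps most likely to fail**

Step 3 (the proposed new method). The β-carbon sits between a methyl-bearing sp2 carbon and a quaternary carbon, so conversion may be low, 1,2-addition may compete, and the enantioselectivity is untested. The fallback uses known chemistry only; it sets out from 5 and comes back at 11. Enone 5 is reduced with BH3·SMe2 and (S)-2-methyl-CBS-oxazaborolidine (THF, −20 °C; the alkenyl side acts as the large group) to (1R)-2,4,4-trimethylcyclohex-2-en-1-ol F1, whose ee can be raised by lipase acetylation. Johnson–Claisen rearrangement (MeC(OEt)3, cat. EtCO2H, 140 °C) delivers the CH2CO2Et group to the ring face that carried the hydroxyl and moves the olefin to the α-position, giving ethyl [(1S)-2,6,6-trimethylcyclohex-2-en-1-yl]acetate F2. LiAlH4 (Et2O, 0 °C) gives 2-[(1S)-2,6,6-trimethylcyclohex-2-en-1-yl]ethan-1-ol F3. I2, PPh3 and imidazole (CH2Cl2) give (6S)-6-(2-iodoethyl)-1,5,5-trimethylcyclohex-1-ene F4. Displacement with LiC≡CH·H2NCH2CH2NH2 in DMSO at rt gives 11.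

Step 9. The Lewis-acidic alane may ionise the very electron-rich benzylic chloride (Friedel–Crafts or methyl-transfer side products) before cross-coupling. The fallback sets out from 11 and comes back at 19, with the roles of the partners swapped. The same methylalumination gives alane 18, which is cleaved with I2 (THF, −30 °C) to (6S)-6-[(3E)-4-iodo-3-methylbut-3-en-1-yl]-1,5,5-trimethylcyclohex-1-ene F5. Separately 17 is treated with Zn dust and LiCl in THF to give (2,3,5,6-tetramethoxybenzyl)zinc chloride F6. Negishi coupling of F5 with F6 (Pd(PPh3)4, THF, rt) gives 19 with retention of the (E) geometry.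

Step 11. Hydroxide may also attack the unhindered methoxy carbon (regioisomer), and base may trigger quinone-methide or chromenol chemistry at the allylic CH2. The fallback sets out from 20 and comes back at 22, and moves the regiochemical decision from a hydrolysis to a sterically controlled etherification. Exhaustive hydrolysis (NaOH aq., EtOH, 60 °C, then cold dilute acid) gives 2,5-dihydroxy-3-{(2E)-3-methyl-5-[(1S)-2,6,6-trimethylcyclohex-2-en-1-yl]pent-2-en-1-yl}cyclohexa-2,5-diene-1,4-dione F7. Fischer-type mono-etherification (MeOH, cat. TsOH, rt, stopped at the monoether) methylates the hydroxyl remote from the side chain and gives 22.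

**Further compounds**

F1 | step 3 | (1R)-2,4,4-trimethylcyclohex-2-en-1-ol | O[C@H]1C(C)=CC(C)(C)CC1
F2 | step 3 | ethyl [(1S)-2,6,6-trimethylcyclohex-2-en-1-yl]acetate | CCOC(=O)C[C@@H]1C(C)=CCCC1(C)C
F3 | step 3 | 2-[(1S)-2,6,6-trimethylcyclohex-2-en-1-yl]ethan-1-ol | OCC[C@@H]1C(C)=CCCC1(C)C
F4 | step 3 | (6S)-6-(2-iodoethyl)-1,5,5-trimethylcyclohex-1-ene | ICC[C@@H]1C(C)=CCCC1(C)C
F5 | step 9 | (6S)-6-[(3E)-4-iodo-3-methylbut-3-en-1-yl]-1,5,5-trimethylcyclohex-1-ene | I/C=C(\C)CC[C@@H]1C(C)=CCCC1(C)C
F6 | step 9 | (2,3,5,6-tetramethoxybenzyl)zinc chloride | COc1cc(OC)c(OC)c(C[Zn]Cl)c1OC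
F7 | step 11 | 2,5-dihydroxy-3-{(2E)-3-methyl-5-[(1S)-2,6,6-trimethylcyclohex-2-en-1-yl]pent-2-en-1-yl}cyclohexa-2,5-diene-1,4-dione | OC1=CC(=O)C(O)=C(C/C=C(\C)CC[C@@H]2C(C)=CCCC2(C)C)C1=O
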